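**Retrosynthetic overview**

1. The target is the ring-closed hemiketal of a hydroxy enone. Opening the left oxepane at the hemiketal C–O bond and cutting the enone between its carbonyl and vinyl carbons (Nozaki–Hiyama–Kishi coupling, then oxidation) gives left aldehyde 15 and right (E)-iodoalkene 30.
2. In the left cyclohexane, the ring-fusion CH next to C(CH3)2 is bonded to the ring carbon bearing CH3 and the ring oxygen. With the exocyclic CH2 on that CH raised to CHO, the two carbons are an aldol pair, and C(CH3)2 leaves the aldehyde only one α-carbon. Their bond closes the ring by D-proline-catalysed 6-enolexo aldolization of achiral, open-chain 3,3-dimethyl-7-oxooctanal (6). The CHO then takes the chiral-pool side chain (Wittig, hydrogenation).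
3. The right oxepane and cyclohexanone form together in an epoxide-opening cascade of the bis-epoxide silyl enol ether of (E)-geranylacetone. Enone blocking then allows axial hydroxymethylation next to the angular methyl and equatorial methyl addition.
4. Ring order: left cyclohexane (step 3), right oxepane plus cyclohexane (step 12), left oxepane by hemiketalization (step 22).

Key step: step 3

Assumption: the facial sense of the proline aldol follows the accepted enamine transition state (electrophile delivered to the enamine face syn to the carboxylic acid, anti aldol), which predicts the (1R,2R) aldol from D-proline.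
Assumption: the target is the thermodynamically preferred ring-chain tautomer of hydroxy enone 33, so oxepane closure and the hemiketal configuration are set by equilibration.
Assumption: the D-fructose-derived ketone epoxidizes (E)-trisubstituted olefins with the (R,R) sense documented for this olefin class.

**Route**

Step 1
Reactants: 1 3-methylbut-2-enal; 2 2-(3-chloropropyl)-2-methyl-1,3-dioxolane
Product: 5 3,3-dimethyl-6-(2-methyl-1,3-dioxolan-2-yl)hexanal, via Grignard reagent 3 (not isolated), via trimethylsilyl enol ether 4 (not isolated)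
Conditions: 2, Mg, THF, reflux; CuBr·SMe2 (5 mol %), Me3SiCl, HMPA, then 1, THF, −78 °C; then K2CO3, MeOH, 0 °C
Reagents that add atoms: none
Why: copper-catalysed, chlorosilane-accelerated conjugate addition of a Grignard reagent to a β,β-disubstituted enal should build the quaternary C(CH3)2 carbon, the enolate being held as silyl enol ether 4 until mild methanolysis frees the aldehyde without touching the dioxolane; no stereocentre is formed.

Step 2
Reactants: 5 3,3-dimethyl-6-(2-methyl-1,3-dioxolan-2-yl)hexanal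
Product: 6 3,3-dimethyl-7-oxooctanal
Conditions: 1 M aq. HCl, THF, 0 °C to rt
Reagents that add atoms: water, O
Why: acid-catalysed ketal hydrolysis unmasks the methyl ketone, short contact at low temperature keeping the keto aldehyde from acid-catalysed aldolization; no stereocentre is formed.

Step 3
Reactants: 6 3,3-dimethyl-7-oxooctanal
Product: 7 (1R,2R)-2-hydroxy-2,6,6-trimethylcyclohexane-1-carbaldehyde
Conditions: D-proline (20 mol %), CH2Cl2 (0.05 M), rt
Reagents that add atoms: none
Why: D-proline condenses chemoselectively with the aldehyde to the (E)-enamine, whose only nucleophilic carbon (the CH2 next to the gem-dimethyl carbon) adds to the methyl ketone activated by a hydrogen bond from the carboxylic acid, and hydrolysis of the iminium ion releases the catalyst. The closest known reaction type is the proline-catalysed intramolecular 6-enolexo aldolization of dialdehydes and keto aldehydes. The cyclohexane closes 6-enolexo (6-exo-trig at the ketone) through a chair in which the ketone chain is equatorial and its methyl axial. The ring CH (C1) is set by the enamine face syn to the carboxylic acid of the D-catalyst, and the carbinol (C2) by the ketone face exposed in that hydrogen-bonded chair, which places CHO and OH trans (anti aldol) and should give (1R,2R). The step needs the aldehyde as donor and the ketone as acceptor, and ring closure ahead of intermolecular condensation: only the aldehyde forms an enamine rapidly, the quaternary carbon leaves it a single enolizable position, a ketone enamine could reach the aldehyde through a six-membered ring only as its disfavoured internal isomer, the gem-dialkyl effect favours cyclization, and the product aldehyde, flanked by two fully substituted carbons, is too hindered to re-enter enamine chemistry (dehydration, epimerization).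

Step 4
Reactants: 7 (1R,2R)-2-hydroxy-2,6,6-trimethylcyclohexane-1-carbaldehyde
Product: 8 (1R,2R)-2,6,6-trimethyl-2-[(triethylsilyl)oxy]cyclohexane-1-carbaldehyde
Conditions: Et3SiOTf, 2,6-lutidine, CH2Cl2, −78 °C
Reagents that add atoms: triethylsilyl trifluoromethanesulfonate, CC[Si](CC)(CC)OS(=O)(=O)C(F)(F)F
Why: silyl triflate silylation of the hindered tertiary alcohol at low temperature blocks retro-aldol cleavage in the basic Wittig step; both stereocentres are untouched.

Step 5
Reactants: 9 (2S)-3-bromo-2-methylpropan-1-ol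
Product: 10 benzyl (2S)-3-bromo-2-methylpropyl ether
Conditions: benzyl 2,2,2-trichloroacetimidate, TfOH (cat.), cyclohexane–CH2Cl2, rt
Reagents that add atoms: benzyl 2,2,2-trichloroacetimidate, N=C(OCc1ccccc1)C(Cl)(Cl)Cl
Why: acid-catalysed imidate benzylation avoids base (oxetane formation or elimination of the bromohydrin); the chiral-pool stereocentre is retained.

Step 6
Reactants: 10 benzyl (2S)-3-bromo-2-methylpropyl ether
Product: 11 [(2S)-3-(benzyloxy)-2-methylpropyl]triphenylphosphonium bromide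
Conditions: PPh3, neat, 110 °C
Reagents that add atoms: triphenylphosphine, c1ccc(cc1)P(c1ccccc1)c1ccccc1
Why: SN2 quaternization of the primary bromide should give the phosphonium salt; the stereocentre is β to phosphorus and is not touched.

Step 7
Reactants: 11 [(2S)-3-(benzyloxy)-2-methylpropyl]triphenylphosphonium bromide; 8 (1R,2R)-2,6,6-trimethyl-2-[(triethylsilyl)oxy]cyclohexane-1-carbaldehyde
Product: 13 triethyl({(1R,2R)-2-[(1Z,3R)-4-(benzyloxy)-3-methylbut-1-en-1-yl]-1,3,3-trimethylcyclohexyl}oxy)silane, via phosphonium ylide 12 (not isolated)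
Conditions: NaN(SiMe3)2, THF, −78 to 0 °C; then 8, 0 °C to reflux
Reagents that add atoms: none
Why: Wittig olefination with the non-stabilized ylide should join the side chain to the hindered aldehyde as the (Z)-alkene (geometry is removed in step 8); no stereocentre is formed and the α-centre of 8 is shielded from enolization by its two fully substituted neighbours.

Step 8
Reactants: 13 triethyl({(1R,2R)-2-[(1Z,3R)-4-(benzyloxy)-3-methylbut-1-en-1-yl]-1,3,3-trimethylcyclohexyl}oxy)silane
Product: 14 (2R)-2-methyl-4-{(1R,2R)-2,6,6-trimethyl-2-[(triethylsilyl)oxy]cyclohexyl}butan-1-ol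
Conditions: H2 (1 atm), Pd(OH)2 on carbon, EtOAc, rt
Reagents that add atoms: none
Why: heterogeneous hydrogenation should saturate the disubstituted alkene and hydrogenolyse the benzyl ether in one operation, the tertiary silyl ether surviving in a non-protic solvent; no stereocentre is formed.

Step 9
Reactants: 14 (2R)-2-methyl-4-{(1R,2R)-2,6,6-trimethyl-2-[(triethylsilyl)oxy]cyclohexyl}butan-1-ol
Product: 15 (2R)-2-methyl-4-{(1R,2R)-2,6,6-trimethyl-2-[(triethylsilyl)oxy]cyclohexyl}butanal
Conditions: Dess–Martin periodinane, NaHCO3, CH2Cl2, 0 °C to rt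
Reagents that add atoms: none
Why: buffered Dess–Martin oxidation should give the aldehyde without epimerizing its α-methyl centre.

Step 10
Reactants: 16 (5E)-6,10-dimethylundeca-5,9-dien-2-one ((E)-geranylacetone)
Product: 17 4-[(2R,3R)-3-{2-[(2R)-3,3-dimethyloxiran-2-yl]ethyl}-3-methyloxiran-2-yl]butan-2-one
Conditions: 1,2:4,5-di-O-isopropylidene-β-D-erythro-2,3-hexodiulo-2,6-pyranose (30 mol % per alkene), 2KHSO5·KHSO4·K2SO4, K2CO3, Bu4NHSO4, aq. Na2B4O7 buffer, MeCN–CH2(OMe)2, 0 °C
Reagents that add atoms: potassium peroxymonosulfate, [K+].[O-]S(=O)(=O)OO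
Why: Shi asymmetric epoxidation through the spiro dioxirane transition state should epoxidize both trisubstituted olefins with the same facial sense, setting the (2R,3R) epoxide whose CH–O carbon becomes the right ring-fusion CH–O and whose quaternary carbon becomes, after inversion, the angular carbon.

Step 11
Reactants: 17 4-[(2R,3R)-3-{2-[(2R)-3,3-dimethyloxiran-2-yl]ethyl}-3-methyloxiran-2-yl]butan-2-one
Product: 19 tert-butyl({4-[(2R,3R)-3-{2-[(2R)-3,3-dimethyloxiran-2-yl]ethyl}-3-methyloxiran-2-yl]but-1-en-2-yl}oxy)dimethylsilane, via lithium enolate 18 (not isolated)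
Conditions: LiN(iPr)2, THF, −78 °C; tBuMe2SiCl, HMPA, −78 to 0 °C
Reagents that add atoms: tert-butyldimethylsilyl chloride, CC(C)(C)[Si](C)(C)Cl
Why: kinetic deprotonation of the methyl ketone at the methyl group and O-silylation should give the terminal silyl enol ether, the epoxides being inert to the amide base at low temperature.

Step 12
Reactants: 19 tert-butyl({4-[(2R,3R)-3-{2-[(2R)-3,3-dimethyloxiran-2-yl]ethyl}-3-methyloxiran-2-yl]but-1-en-2-yl}oxy)dimethylsilane
Product: 20 (3R,5aR,9aR)-3-[(tert-butyldimethylsilyl)oxy]-2,2,5a-trimethyloctahydro-1-benzoxepin-7(2H)-one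
Conditions: tBuMe2SiOTf (20 mol %), 2,6-di-tert-butyl-4-methylpyridine (30 mol %), CH2Cl2, −78 °C
Reagents that add atoms: none
Why: the silyl triflate activates the terminal epoxide, whose tertiary carbon is attacked by the oxygen of the internal epoxide to give a bicyclic epoxonium ion that the silyl enol ether carbon opens at its tertiary carbon with inversion (epoxide-opening oxa- and carbacyclization cascade, copying the presumed biogenesis of this half), so oxepane and cyclohexanone should form together, trans-fused because the (E)-olefin geometry is relayed by anti opening, with silyl transfer from the enol ether to the former epoxide oxygen regenerating the promoter.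

Step 13
Reactants: 20 (3R,5aR,9aR)-3-[(tert-butyldimethylsilyl)oxy]-2,2,5a-trimethyloctahydro-1-benzoxepin-7(2H)-one
Product: 23 (3R,5aR,9aR)-3-[(tert-butyldimethylsilyl)oxy]-2,2,5a-trimethyl-3,4,5,5a,6,9a-hexahydro-1-benzoxepin-7(2H)-one, via lithium enolate 21 (not isolated), via trimethylsilyl enol ether 22 (not isolated)
Conditions: LiN(iPr)2, THF, −78 °C; Me3SiCl; then Pd(OAc)2 (1.1 equiv), MeCN, rt
Reagents that add atoms: none
Why: kinetic deprotonation should occur at the CH2 remote from the quaternary carbon, and Saegusa–Ito dehydrogenation of that silyl enol ether gives the enone, which leaves the CH2 next to the angular methyl as the only enolizable position.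

Step 14
Reactants: 23 (3R,5aR,9aR)-3-[(tert-butyldimethylsilyl)oxy]-2,2,5a-trimethyl-3,4,5,5a,6,9a-hexahydro-1-benzoxepin-7(2H)-one
Product: 25 (3R,5aR,6R,9aR)-3-[(tert-butyldimethylsilyl)oxy]-6-(hydroxymethyl)-2,2,5a-trimethyl-3,4,5,5a,6,9a-hexahydro-1-benzoxepin-7(2H)-one, via lithium dienolate 24 (not isolated)
Conditions: LiN(iPr)2, THF, −78 °C; then CH2O (gas), −78 °C; aq. NH4Cl
Reagents that add atoms: formaldehyde, C=O
Why: kinetic α′-deprotonation of the enone and aldol addition to monomeric formaldehyde; the electrophile should enter anti to the pseudoaxial angular methyl on the adjacent quaternary carbon, setting the new CH centre with its C–C bond axial and trans to that methyl.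

Step 15
Reactants: 25 (3R,5aR,6R,9aR)-3-[(tert-butyldimethylsilyl)oxy]-6-(hydroxymethyl)-2,2,5a-trimethyl-3,4,5,5a,6,9a-hexahydro-1-benzoxepin-7(2H)-one
Product: 26 (3R,5aR,6R,9aR)-3-[(tert-butyldimethylsilyl)oxy]-6-(hydroxymethyl)-2,2,5a-trimethyloctahydro-1-benzoxepin-7(2H)-one
Conditions: H2 (1 atm), Pd on carbon, EtOAc, rt
Reagents that add atoms: none
Why: chemoselective hydrogenation of the conjugated C=C under neutral conditions removes the blocking unsaturation without epimerizing the α-centre; no stereocentre is formed.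

Step 16
Reactants: 26 (3R,5aR,6R,9aR)-3-[(tert-butyldimethylsilyl)oxy]-6-(hydroxymethyl)-2,2,5a-trimethyloctahydro-1-benzoxepin-7(2H)-one
Product: 27 (3R,5aR,6R,7S,9aR)-3-[(tert-butyldimethylsilyl)oxy]-6-(hydroxymethyl)-2,2,5a,7-tetramethyldecahydro-1-benzoxepin-7-ol
Conditions: CeCl3, MeMgBr (4 equiv), THF, −78 °C
Reagents that add atoms: methylmagnesium bromide, C[Mg]Br
Why: 1,2-addition of the weakly basic organocerium reagent; the axial trajectory is blocked by the syn-axial angular methyl of the locked trans-fused chair, so methyl should enter equatorially and give the axial tertiary hydroxyl, cis to the angular methyl and trans to the hydroxymethyl group.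

Step 17
Reactants: 27 (3R,5aR,6R,7S,9aR)-3-[(tert-butyldimethylsilyl)oxy]-6-(hydroxymethyl)-2,2,5a,7-tetramethyldecahydro-1-benzoxepin-7-ol
Product: 28 (3R,5aR,6R,7S,9aR)-6-(hydroxymethyl)-2,2,5a,7-tetramethyldecahydro-1-benzoxepine-3,7-diol
Conditions: Bu4NF, THF, 50 °C
Reagents that add atoms: none
Why: fluoride desilylation frees the secondary hydroxyl now that all enolate chemistry is finished; no stereocentre is affected.

Step 18
Reactants: 28 (3R,5aR,6R,7S,9aR)-6-(hydroxymethyl)-2,2,5a,7-tetramethyldecahydro-1-benzoxepine-3,7-diol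
Product: 29 (5aR,6S,7S,9aR)-7-hydroxy-2,2,5a,7-tetramethyl-3-oxodecahydro-1-benzoxepine-6-carbaldehyde
Conditions: Dess–Martin periodinane (3 equiv), NaHCO3, CH2Cl2, 0 °C to rt
Reagents that add atoms: none
Why: Dess–Martin oxidation should convert the primary alcohol to the aldehyde and the secondary alcohol to the oxepanone in one operation, the tertiary alcohol being inert and the buffered, non-basic medium sparing the β-hydroxy aldehyde from retro-aldol cleavage.

Step 19
Reactants: 29 (5aR,6S,7S,9aR)-7-hydroxy-2,2,5a,7-tetramethyl-3-oxodecahydro-1-benzoxepine-6-carbaldehyde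
Product: 30 (5aR,6S,7S,9aR)-7-hydroxy-6-[(E)-2-iodoethenyl]-2,2,5a,7-tetramethyloctahydro-1-benzoxepin-3(2H)-one
Conditions: CrCl2 (6 equiv), CHI3 (2 equiv), THF–1,4-dioxane, 0 °C to rt
Reagents that add atoms: iodoform, IC(I)I
Why: Takai olefination is aldehyde-selective, non-basic and (E)-selective, so the iodoalkene should form without touching the ketone, the free tertiary alcohol or the axial α-centre.

Step 20
Reactants: 30 (5aR,6S,7S,9aR)-7-hydroxy-6-[(E)-2-iodoethenyl]-2,2,5a,7-tetramethyloctahydro-1-benzoxepin-3(2H)-one; 15 (2R)-2-methyl-4-{(1R,2R)-2,6,6-trimethyl-2-[(triethylsilyl)oxy]cyclohexyl}butanal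
Product: 31 (5aR,6S,7S,9aR)-7-hydroxy-6-[(1E,4R)-3-hydroxy-4-methyl-6-{(1R,2R)-2,6,6-trimethyl-2-[(triethylsilyl)oxy]cyclohexyl}hex-1-en-1-yl]-2,2,5a,7-tetramethyloctahydro-1-benzoxepin-3(2H)-one (both carbinol epimers)
Conditions: CrCl2 (4 equiv), NiCl2 (2 mol %), DMSO, rt
Reagents that add atoms: none
Why: Nozaki–Hiyama–Kishi coupling joins the halves with retention of the (E)-geometry and is selective for the aldehyde over the ketone and the free hydroxyls; the new carbinol centre is inconsequential because it is oxidized in step 21.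

Step 21
Reactants: 31 (5aR,6S,7S,9aR)-7-hydroxy-6-[(1E,4R)-3-hydroxy-4-methyl-6-{(1R,2R)-2,6,6-trimethyl-2-[(triethylsilyl)oxy]cyclohexyl}hex-1-en-1-yl]-2,2,5a,7-tetramethyloctahydro-1-benzoxepin-3(2H)-one
Product: 32 (5aR,6S,7S,9aR)-7-hydroxy-2,2,5a,7-tetramethyl-6-[(1E,4R)-4-methyl-3-oxo-6-{(1R,2R)-2,6,6-trimethyl-2-[(triethylsilyl)oxy]cyclohexyl}hex-1-en-1-yl]octahydro-1-benzoxepin-3(2H)-one
Conditions: Dess–Martin periodinane, NaHCO3, CH2Cl2, 0 °C
Reagents that add atoms: none
Why: Dess–Martin oxidation of the allylic alcohol should give the (E)-enone under buffered conditions that spare the α-methyl stereocentre.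

Step 22
Reactants: 32 (5aR,6S,7S,9aR)-7-hydroxy-2,2,5a,7-tetramethyl-6-[(1E,4R)-4-methyl-3-oxo-6-{(1R,2R)-2,6,6-trimethyl-2-[(triethylsilyl)oxy]cyclohexyl}hex-1-en-1-yl]octahydro-1-benzoxepin-3(2H)-one
Product: 34 (5aR,6S,7S,9aR)-7-hydroxy-6-{(E)-2-[(2R,3R,5aR,9aR)-2-hydroxy-3,6,6,9a-tetramethyldecahydro-1-benzoxepin-2-yl]ethenyl}-2,2,5a,7-tetramethyloctahydro-1-benzoxepin-3(2H)-one, via hydroxy enone 33 (not isolated)
Conditions: HF·pyridine, pyridine, THF, 0 °C to rt
Reagents that add atoms: none
Why: buffered fluoride desilylation frees the tertiary hydroxyl, which should add to the enone carbonyl to close the left oxepane as the hemiketal, the hemiketal carbon equilibrating to the configuration with the alkenyl group trans to the neighbouring methyl.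

**Compound list**

1 | 3-methylbut-2-enal | CC(C)=CC=O | starting material
2 | 2-(3-chloropropyl)-2-methyl-1,3-dioxolane | CC1(CCCCl)OCCO1 | starting material
3 | [3-(2-methyl-1,3-dioxolan-2-yl)propyl]magnesium chloride | CC1(CCC[Mg]Cl)OCCO1 | intermediate (not isolated)
4 | {[3,3-dimethyl-6-(2-methyl-1,3-dioxolan-2-yl)hex-1-en-1-yl]oxy}trimethylsilane (E/Z mixture) | C[Si](C)(C)OC=CC(C)(C)CCCC1(C)OCCO1 | intermediate (not isolated)
5 | 3,3-dimethyl-6-(2-methyl-1,3-dioxolan-2-yl)hexanal | O=CCC(C)(C)CCCC1(C)OCCO1 | intermediate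
6 | 3,3-dimethyl-7-oxooctanal | CC(=O)CCCC(C)(C)CC=O | intermediate
7 | (1R,2R)-2-hydroxy-2,6,6-trimethylcyclohexane-1-carbaldehyde | O=C[C@@H]1C(C)(C)CCC[C@@]1(C)O | intermediate
8 | (1R,2R)-2,6,6-trimethyl-2-[(triethylsilyl)oxy]cyclohexane-1-carbaldehyde | O=C[C@@H]1C(C)(C)CCC[C@@]1(C)O[Si](CC)(CC)CC | intermediate
9 | (2S)-3-bromo-2-methylpropan-1-ol | C[C@@H](CO)CBr | starting material
10 | benzyl (2S)-3-bromo-2-methylpropyl ether | C[C@@H](COCc1ccccc1)CBr | intermediate
11 | [(2S)-3-(benzyloxy)-2-methylpropyl]triphenylphosphonium bromide | C[C@@H](COCc1ccccc1)C[P+](c1ccccc1)(c1ccccc1)c1ccccc1.[Br-] | intermediate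
12 | [(2S)-3-(benzyloxy)-2-methylpropylidene]triphenylphosphorane | C[C@@H](COCc1ccccc1)C=P(c1ccccc1)(c1ccccc1)c1ccccc1 | intermediate (not isolated)
13 | triethyl({(1R,2R)-2-[(1Z,3R)-4-(benzyloxy)-3-methylbut-1-en-1-yl]-1,3,3-trimethylcyclohexyl}oxy)silane | C[C@@H](COCc1ccccc1)/C=C\[C@@H]1C(C)(C)CCC[C@@]1(C)O[Si](CC)(CC)CC | intermediate
14 | (2R)-2-methyl-4-{(1R,2R)-2,6,6-trimethyl-2-[(triethylsilyl)oxy]cyclohexyl}butan-1-ol | C[C@@H](CO)CC[C@@H]1C(C)(C)CCC[C@@]1(C)O[Si](CC)(CC)CC | intermediate
15 | (2R)-2-methyl-4-{(1R,2R)-2,6,6-trimethyl-2-[(triethylsilyl)oxy]cyclohexyl}butanal | C[C@@H](C=O)CC[C@@H]1C(C)(C)CCC[C@@]1(C)O[Si](CC)(CC)CC | intermediate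
16 | (5E)-6,10-dimethylundeca-5,9-dien-2-one | CC(=O)CC/C=C(\C)CCC=C(C)C | starting material
17 | 4-[(2R,3R)-3-{2-[(2R)-3,3-dimethyloxiran-2-yl]ethyl}-3-methyloxiran-2-yl]butan-2-one | CC(=O)CC[C@H]1O[C@]1(C)CC[C@H]1OC1(C)C | intermediate
18 | lithium enolate of 17 (terminal, kinetic) | [Li]OC(=C)CC[C@H]1O[C@]1(C)CC[C@H]1OC1(C)C | intermediate (not isolated)
19 | tert-butyl({4-[(2R,3R)-3-{2-[(2R)-3,3-dimethyloxiran-2-yl]ethyl}-3-methyloxiran-2-yl]but-1-en-2-yl}oxy)dimethylsilane | C=C(O[Si](C)(C)C(C)(C)C)CC[C@H]1O[C@]1(C)CC[C@H]1OC1(C)C | intermediate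
20 | (3R,5aR,9aR)-3-[(tert-butyldimethylsilyl)oxy]-2,2,5a-trimethyloctahydro-1-benzoxepin-7(2H)-one (trans-fused) | C1[C@@]2(C)CC[C@@H](O[Si](C)(C)C(C)(C)C)C(C)(C)O[C@@H]2CCC1=O | intermediate
21 | lithium enolate of 20 (C7–C8 enolate) | C1[C@@]2(C)CC[C@@H](O[Si](C)(C)C(C)(C)C)C(C)(C)O[C@@H]2CC=C1O[Li] | intermediate (not isolated)
22 | C7–C8 trimethylsilyl enol ether of 20 | C1[C@@]2(C)CC[C@@H](O[Si](C)(C)C(C)(C)C)C(C)(C)O[C@@H]2CC=C1O[Si](C)(C)C | intermediate (not isolated)
23 | (3R,5aR,9aR)-3-[(tert-butyldimethylsilyl)oxy]-2,2,5a-trimethyl-3,4,5,5a,6,9a-hexahydro-1-benzoxepin-7(2H)-one | C1[C@@]2(C)CC[C@@H](O[Si](C)(C)C(C)(C)C)C(C)(C)O[C@@H]2C=CC1=O | intermediate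
24 | lithium cross-conjugated dienolate of 23 (C6–C7 enolate) | [Li]OC1=C[C@@]2(C)CC[C@@H](O[Si](C)(C)C(C)(C)C)C(C)(C)O[C@@H]2C=C1 | intermediate (not isolated)
25 | (3R,5aR,6R,9aR)-3-[(tert-butyldimethylsilyl)oxy]-6-(hydroxymethyl)-2,2,5a-trimethyl-3,4,5,5a,6,9a-hexahydro-1-benzoxepin-7(2H)-one | OC[C@H]1[C@@]2(C)CC[C@@H](O[Si](C)(C)C(C)(C)C)C(C)(C)O[C@@H]2C=CC1=O | intermediate
26 | (3R,5aR,6R,9aR)-3-[(tert-butyldimethylsilyl)oxy]-6-(hydroxymethyl)-2,2,5a-trimethyloctahydro-1-benzoxepin-7(2H)-one | OC[C@H]1[C@@]2(C)CC[C@@H](O[Si](C)(C)C(C)(C)C)C(C)(C)O[C@@H]2CCC1=O | intermediate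
27 | (3R,5aR,6R,7S,9aR)-3-[(tert-butyldimethylsilyl)oxy]-6-(hydroxymethyl)-2,2,5a,7-tetramethyldecahydro-1-benzoxepin-7-ol | OC[C@H]1[C@@]2(C)CC[C@@H](O[Si](C)(C)C(C)(C)C)C(C)(C)O[C@@H]2CC[C@]1(C)O | intermediate
28 | (3R,5aR,6R,7S,9aR)-6-(hydroxymethyl)-2,2,5a,7-tetramethyldecahydro-1-benzoxepine-3,7-diol | OC[C@H]1[C@@]2(C)CC[C@@H](O)C(C)(C)O[C@@H]2CC[C@]1(C)O | intermediate
29 | (5aR,6S,7S,9aR)-7-hydroxy-2,2,5a,7-tetramethyl-3-oxodecahydro-1-benzoxepine-6-carbaldehyde | O=C[C@H]1[C@@]2(C)CCC(=O)C(C)(C)O[C@@H]2CC[C@]1(C)O | intermediate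
30 | (5aR,6S,7S,9aR)-7-hydroxy-6-[(E)-2-iodoethenyl]-2,2,5a,7-tetramethyloctahydro-1-benzoxepin-3(2H)-one | I/C=C/[C@H]1[C@@]2(C)CCC(=O)C(C)(C)O[C@@H]2CC[C@]1(C)O | intermediate
31 | (5aR,6S,7S,9aR)-7-hydroxy-6-[(1E,4R)-3-hydroxy-4-methyl-6-{(1R,2R)-2,6,6-trimethyl-2-[(triethylsilyl)oxy]cyclohexyl}hex-1-en-1-yl]-2,2,5a,7-tetramethyloctahydro-1-benzoxepin-3(2H)-one (carbinol epimers) | C[C@@H](C(O)/C=C/[C@H]1[C@@]2(C)CCC(=O)C(C)(C)O[C@@H]2CC[C@]1(C)O)CC[C@@H]1C(C)(C)CCC[C@@]1(C)O[Si](CC)(CC)CC | intermediate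
32 | (5aR,6S,7S,9aR)-7-hydroxy-2,2,5a,7-tetramethyl-6-[(1E,4R)-4-methyl-3-oxo-6-{(1R,2R)-2,6,6-trimethyl-2-[(triethylsilyl)oxy]cyclohexyl}hex-1-en-1-yl]octahydro-1-benzoxepin-3(2H)-one | C[C@@H](C(=O)/C=C/[C@H]1[C@@]2(C)CCC(=O)C(C)(C)O[C@@H]2CC[C@]1(C)O)CC[C@@H]1C(C)(C)CCC[C@@]1(C)O[Si](CC)(CC)CC | intermediate
33 | (5aR,6S,7S,9aR)-7-hydroxy-6-{(1E,4R)-6-[(1R,2R)-2-hydroxy-2,6,6-trimethylcyclohexyl]-4-methyl-3-oxohex-1-en-1-yl}-2,2,5a,7-tetramethyloctahydro-1-benzoxepin-3(2H)-one | C[C@@H](C(=O)/C=C/[C@H]1[C@@]2(C)CCC(=O)C(C)(C)O[C@@H]2CC[C@]1(C)O)CC[C@@H]1C(C)(C)CCC[C@@]1(C)O | intermediate (not isolated)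
34 | (5aR,6S,7S,9aR)-7-hydroxy-6-{(E)-2-[(2R,3R,5aR,9aR)-2-hydroxy-3,6,6,9a-tetramethyldecahydro-1-benzoxepin-2-yl]ethenyl}-2,2,5a,7-tetramethyloctahydro-1-benzoxepin-3(2H)-one | C[C@@H]1CC[C@@H]2C(C)(C)CCC[C@@]2(C)O[C@@]1(O)/C=C/[C@H]1[C@@]2(C)CCC(=O)C(C)(C)O[C@@H]2CC[C@]1(C)O | target

**Step count and risks**

Total steps: 22. Longest linear sequence: 13 steps (steps 10 to 22).

Steps most likely to fail:

Step 3. The enamine carbon is flanked by a quaternary carbon and must attack a methyl ketone, so C–C bond formation may be slow. Intermolecular aldehyde self-condensation, retro-aldol erosion of the trans selectivity or dehydration to the cyclohexene carbaldehyde could then take over.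

Step 7. The aldehyde sits between two fully substituted carbons and the ylide is β-branched, so carbonyl addition may fail and the ylide may instead act as a base (enolization, epimerization). Fallback, setting out from 10 and 8 and returning at 14: Finkelstein exchange (NaI, acetone) converts 10 into benzyl (2S)-3-iodo-2-methylpropyl ether F1. Lithium–iodine exchange (t-BuLi, Et2O, −78 °C) gives [(2R)-3-(benzyloxy)-2-methylpropyl]lithium F2, a far smaller and more reactive nucleophile than the ylide. Its 1,2-addition to 8 gives (3R)-4-(benzyloxy)-3-methyl-1-{(1S,2R)-2,6,6-trimethyl-2-[(triethylsilyl)oxy]cyclohexyl}butan-1-ol F3 as a mixture of carbinol epimers. NaH, CS2 and MeI give its S-methyl xanthate F4. Barton–McCombie deoxygenation (Bu3SnH, AIBN, toluene, 110 °C) gives triethyl({(1R,2R)-2-[(3R)-4-(benzyloxy)-3-methylbutyl]-1,3,3-trimethylcyclohexyl}oxy)silane F5. Hydrogenolysis (H2, Pd(OH)2 on carbon) gives 14.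

Step 16. The axial hydroxymethyl group next to the ketone hinders the equatorial trajectory, so facial selectivity may be poor or the reagent may enolize the ketone. Fallback, setting out from 26 and returning at 28: the primary hydroxyl is silylated (tBuMe2SiCl, imidazole, DMF) to give the bis(tert-butyldimethylsilyl) ether of 26, F6. Corey–Chaykovsky methylenation with dimethylsulfoxonium methylide (Me3S(O)I, NaH, DMSO) forms the new C–C bond equatorially under thermodynamic betaine control and gives the spiro-epoxide with axial oxygen F7. LiEt3BH opens the epoxide at its CH2 to give the bis(tert-butyldimethylsilyl) ether of 28, F8, with the methyl equatorial and the hydroxyl axial. Bu4NF removes both silyl groups and gives 28.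

Further compounds
F1 | step 7 | benzyl (2S)-3-iodo-2-methylpropyl ether | C[C@@H](COCc1ccccc1)CI
F2 | step 7 | [(2R)-3-(benzyloxy)-2-methylpropyl]lithium | C[C@@H](COCc1ccccc1)C[Li]
F3 | step 7 | (3R)-4-(benzyloxy)-3-methyl-1-{(1S,2R)-2,6,6-trimethyl-2-[(triethylsilyl)oxy]cyclohexyl}butan-1-ol (carbinol epimers) | C[C@@H](COCc1ccccc1)CC(O)[C@@H]1C(C)(C)CCC[C@@]1(C)O[Si](CC)(CC)CC
F4 | step 7 | O-[(3R)-4-(benzyloxy)-3-methyl-1-{(1S,2R)-2,6,6-trimethyl-2-[(triethylsilyl)oxy]cyclohexyl}butyl] S-methyl carbonodithioate | C[C@@H](COCc1ccccc1)CC(OC(=S)SC)[C@@H]1C(C)(C)CCC[C@@]1(C)O[Si](CC)(CC)CC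
F5 | step 7 | triethyl({(1R,2R)-2-[(3R)-4-(benzyloxy)-3-methylbutyl]-1,3,3-trimethylcyclohexyl}oxy)silane | C[C@@H](COCc1ccccc1)CC[C@@H]1C(C)(C)CCC[C@@]1(C)O[Si](CC)(CC)CC
F6 | step 16 | (3R,5aR,6R,9aR)-3-[(tert-butyldimethylsilyl)oxy]-6-{[(tert-butyldimethylsilyl)oxy]methyl}-2,2,5a-trimethyloctahydro-1-benzoxepin-7(2H)-one | CC(C)(C)[Si](C)(C)OC[C@H]1[C@@]2(C)CC[C@@H](O[Si](C)(C)C(C)(C)C)C(C)(C)O[C@@H]2CCC1=O
F7 | step 16 | spiro-epoxide of F6 at the ring carbonyl carbon (CH2 equatorial, O axial and cis to the angular methyl) | CC(C)(C)[Si](C)(C)OC[C@H]1[C@@]2(C)CC[C@@H](O[Si](C)(C)C(C)(C)C)C(C)(C)O[C@@H]2CC[C@]1(C3)O3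
F8 | step 16 | (3R,5aR,6R,7S,9aR)-3-[(tert-butyldimethylsilyl)oxy]-6-{[(tert-butyldimethylsilyl)oxy]methyl}-2,2,5a,7-tetramethyldecahydro-1-benzoxepin-7-ol | CC(C)(C)[Si](C)(C)OC[C@H]1[C@@]2(C)CC[C@@H](O[Si](C)(C)C(C)(C)C)C(C)(C)O[C@@H]2CC[C@]1(C)O
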